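The data are calculated for substances that don't exist; noise was put on by code.

After 80.0 min at −8 °C the alpha run holds more target than the theta run, 30 % against 18 %, and alpha also holds more catalyst, 180 mM against 110 mM. From that comparison the examination starts, on flasks in which starting material and partner meet on a catalyst and give the target.

in all of them: starting material 0.80 M
- delta: partner 0.64 M; second substrate 0.17 M; catalyst 110 mM; temperature −30 °C; run made earlier
- theta: partner 0.64 M; second substrate 0.27 M; catalyst 110 mM; temperature −8 °C; run made earlier
- eta: partner 0.64 M; second substrate 0.37 M; catalyst 110 mM; temperature −30 °C; run made earlier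
- alpha: partner 0.64 M; second substrate 0.16 M; catalyst 180 mM; temperature −8 °C; run made earlier
- Monday's: partner 0.640 M; second substrate 0.160 M; catalyst 110 mM; temperature 0 °C; time 2.0 h
- Tuesday's: partner 0.640 M; second substrate 0.500 M; catalyst 200 mM; temperature −40 °C; time 2.0 h

delta run (percent of the starting material charged)

| time / h | target / % |
|---|---|
| 0.667 | 7 |
| 1.33 | 3 |
| 3.00 | 8 |
| 4.00 | 13 |
| 6.00 | 17 |

theta run (percent of the starting material charged)

| time / min | target / % |
|---|---|
| 6.00 | 5 |
| 12.0 | 6 |
| 25.0 | 8 |
| 40.0 | 12 |
| 80.0 | 18 |

eta run (percent of the starting material charged)

| time / h | target / % |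
|---|---|
| 1.00 | 3 |
| 2.00 | 10 |
| 4.00 | 12 |
| 6.00 | 15 |

alpha run (percent of the starting material charged)

| time / min | target / % |
|---|---|
| 6.00 | 7 |
| 12.0 | 8 |
| 25.0 | 13 |
| 40.0 | 20 |
| 80.0 | 30 |

(standard deviation of a reading: 2 percentage points)

1. which of the two ends with the higher amount of target, in percent of the starting material charged ("neither" if they lie within 2 percentage points) (Monday's / Tuesday's / neither)
2. target at the end, in percent of the starting material charged, Monday's
3. target at the end, in percent of the starting material charged, Tuesday's



Which concentration sets the rate? The catalyst, as far as these readings go. Alpha over theta gives a target ratio of 1.67 and a catalyst ratio of 1.64, so I take the rate as first order in c_catalyst. But those two runs also differ in second substrate, 0.16 M against 0.27 M, and that is the next question.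

And second substrate? The eta run holds twice the second substrate of the delta run at −30 °C, yet gives 15 % against 17 % at 6.00 h, a gap of the size of the scatter. So c_second substrate does not show in the target's rate up to 0.37 M, but Tuesday's 0.500 M lies beyond every run.

And partner? Starting material and partner stand at 0.80 M and 0.640 M in each run and in both flasks, so their orders cannot be read, and they can sit inside one number.

Which number? A pseudo-first-order time constant τ, with target fraction y = 1 − exp(−t/τ). Theta's last reading gives 6.72 h and delta's gives 32.2 h, both at 110 mM. Call the theta value the reference time constant: with starting material and partner as charged, I take τ as scaling with one over c_catalyst, and its logarithm as straight in temperature over this short span.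

Your numbers? For Monday's, τ is 3.80 h, so 40.9 % in 2.0 h. For Tuesday's, τ is 36.1 h, so 5.39 %.

Where is that weak? In Monday's flask. The τ read from the alpha run lengthens from 179 min at 40.0 min to 224 min at 80.0 min, and my reckoning holds τ constant. My Monday's figure should therefore run high.

The forecast says Monday's, with 36 % for Monday's and 5 % for Tuesday's, and it also finds the rate “first order in catalyst”. Its Monday's figure lies below mine.

The flasks give 37.4 % for Monday's and 5.06 % for Tuesday's, so Monday's ends higher.

    starting material + partner + catalyst → catalyst + target (k = 0.0930 /M²/min, Ea = 43.0 kJ/mol)
    partner → decomposed reagent (k = 5.80 × 10⁻⁴ /min, Ea = 88.0 kJ/mol)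
    second substrate + partner + catalyst → catalyst + second product (k = 0.160 /M²/min, Ea = 44.0 kJ/mol)
    (constants at 0 °C)

Read backwards, Tuesday's 5.06 % means τ = 38.5 h, against 36.1 h reckoned. The neighbouring flask repeats Tuesday's at −15 °C, with the same 200 mM of catalyst and the same 2.0 h. Moving Tuesday's reckoned τ along the same temperature line, which runs through the reference time constant, gives its τ as 6.08 h, and that gives 28.0 % target. That neighbouring flask gives 25.4 %, with 37 % of its partner charge left.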